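Assumption (remark on the chemistry): the target carries no stereodescriptor and is treated as having no stereogenic element to control; if rotation about the crowded bonds at C1 of ring A were slow, the material would form as the racemate. Ring A is numbered C1 (methide carbon), C2 (4-hydroxyphenyl), C3 and C4 (hydrogen), C5 (CH2OH), C6 (arylethynyl).

## Structural features

Selaginellin is built on one benzene ring A that carries four contiguous carbon substituents. C1 holds the methide carbon, which is bound to a 4-hydroxyphenyl ring and, through an exocyclic C=C bond, to a cyclohexa-2,5-dien-1-one ring (a para-quinone methide). C2 holds a 4-hydroxyphenyl ring, C5 a hydroxymethyl group and C6 a (4-hydroxyphenyl)ethynyl group. There is no stereocentre, and because the quinone methide ring and the phenol ring on the methide carbon interchange by tautomerism, the C=C geometry poses no question. The fragile parts are the quinone methide (electrophilic at the methide carbon), the diarylalkyne flanked by two potential oxygen nucleophiles (the C5 CH2OH and, at the precursor stage, the C1 carbinol), and four free hydroxyl groups. The real difficulty is the 1,2,3,4-tetrasubstituted pattern of ring A: C1 lies between the C2 aryl and the C6 alkyne, so every bond to C1 and its neighbours is made at a doubly ortho-substituted site. Three of the appendages are the same 4-oxyphenyl unit, so one protected 4-halophenol serves repeatedly. The key step exploits the adjacency of C1 and C2, which carry one electrophile-derived carbon (the acyl carbon) and one nucleophile-derived carbon (the aryl group). It also exploits C6, which can hold a chlorine that polarises a C1–C2 aryne and later becomes the handle for the alkyne.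

The mapping of ring A onto the aryne precursor was checked position by position and is consistent: the sulfonate-bearing carbon is C2, the iodine-bearing carbon C1, the chlorine-bearing carbon C6 and the CH2O-bearing carbon C5. The precursor is therefore kept as designed, and the changes concern how it is reached and how the product is carried on. The aryl acetal is cleaved without protic acid so that the silyl ether survives. The alkynylation is run without copper. The final unmasking is a single acidic operation with no fluoride or base, so that no free alkoxide sits next to the alkyne.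

## Logic of the disconnections

29 ⇐ 27 (through 28). No carbon–carbon bond is cut. The exocyclic C=C of the quinone methide is traced back to a tertiary C–OH, and the five O–H groups to three methoxymethyl acetals, one silyl ether and the carbinol. The reason is that the electrophilic quinone methide should appear last. The gain is a precursor that is inert to organometallic reagents. The demand is that one acidic operation cleaves all four protecting groups and ionises the carbinol without touching the alkyne or the benzylic alcohol.

27 ⇐ 25 + 26 (26 from 2). The bond between the carbinol carbon and one of its two identical 4-oxyphenyl groups is cut. Because the two aryl groups are the same, either can come last, and the acceptor is a non-enolisable ketone. The gain is the removal of the quaternary carbon. The demand is clean 1,2-addition to a carbonyl group whose ring A neighbour is substituted at both ortho positions.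

25 ⇐ 24 + 9. The C6–C(sp) bond is cut. The chlorine that steered the aryne sits ortho to the carbonyl group and is thereby activated for oxidative addition, so no extra handle has to be installed. The gain is the removal of the whole arylethynyl arm. The demand is a catalyst that inserts into a hindered carbon–chlorine bond and does not oligomerise the alkyne.

24 ⇐ 18 + 19 + 5 (key disconnection). The C2–aryl bond and the C1–C(=O) bond are cut together. These are the two most crowded adjacent bonds of ring A, and an aryne between C1 and C2 makes both in one operation, with the nucleophilic partner on C2 and the electrophilic partner on C1. The gain is that ring A falls back to a simple trisubstituted benzene. The demands are regioselective arylation at C2, a single acyl transfer, and survival of the ortho-chloro arylmagnesium.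

18 ⇐ 17 ⇐ 15. The O–S bond and then the O–CH2 bond of the acetal are exchanged. The sulfonate is the leaving group for aryne release, whereas the acetal was needed earlier as the directing group. The demand is cleavage of an aryl acetal in the presence of a benzylic silyl ether.

15 ⇐ 13 (through 14). The carbon–iodine bond is cut. The position between the chlorine and the acetal oxygen is the most acidic ring position and is addressed by directed metalation. The demand is a temperature at which the ortho-chloro aryllithium does not lose LiCl.

13 ⇐ 12 ⇐ 11 ⇐ 10. The O–Si bond, a C–H bond (aldehyde to alcohol) and the O–CH2 bond are undone. This reaches a commercial benzaldehyde that already holds the chlorine, the oxygen and the one-carbon unit in the correct 1,2,4-relationship.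

Side arms. 19 ⇐ 2 ⇐ 1 (carbon–magnesium, then O–CH2). 5 ⇐ 4 ⇐ 3 (O–CH2, then the amide C–N bond). 9 ⇐ 8 ⇐ 7 ⇐ 6 (C–Si, the aryl–alkyne bond, then O–CH2). Each arm ends in a para-substituted phenol and puts no demand on selectivity.

## Other disconnections considered

Alternative 1: Ring A is taken back to the dihydro level and cut at C3–C4. This opens it to butenolide A1, a 5,5-diaryl-furan-2(5H)-one with a 1-[(methoxymethoxy)methyl]vinyl group on C3 and a 1-arylvinyl group on C4.
- Forward key step: heating A1 should cause thermal disrotatory 6π-electrocyclisation to the cyclohexa-1,3-diene A2. Dehydrogenation (DDQ) would give the aromatic phthalide A3. The lactone carbonyl at C6 then still has to become the arylalkyne: reduction to the lactol, homologation with the Ohira–Bestmann reagent, and Sonogashira coupling with 7.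
- In favour: the diarylmethyl carbon and the carbons that become C1 and C6 are joined in a small ring before the benzene exists, so no bond is made to a doubly ortho-substituted arene. The substitution pattern follows from connectivity alone. On this point it is better than the chosen plan, which relies on an electronic bias. The late Sonogashira would use an unhindered aryl iodide, which is also better than coupling at a hindered chloride. The reaction needs no reagent.
- Against: A1 is a tetrasubstituted alkene carrying two different 1,1-disubstituted vinyl groups next to a gem-diaryl carbon. Making it requires two successive, regiocontrolled couplings. The planar s-cis,s-cis arrangement needed for closure is sterically costly, so high temperatures and competing diene polymerisation are to be expected.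
- Comparison: the key step makes one carbon–carbon bond, against two in the chosen plan. Three oxidation-level adjustments follow it. The route would probably be several steps longer. Mechanistically it is the simpler step.

Alternative 2: Ring A is cut at C1–C6, C2–C3 and C4–C5. This leads to acetylene and the silicon-tethered diyne A4, the alkynyl(dimethyl)silyl ether of a 1,1,3-triaryl propargylic alcohol.
- Forward key step: RhCl(PPh3)3 under acetylene should cyclotrimerise A4 with acetylene to the benzoxasilole A5. The C6–Si bond would then be exchanged for carbon, for example by ipso-iodination with ICl and Sonogashira coupling with 9.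
- In favour: three carbon–carbon bonds and ring A are made in one catalytic step, which is better bond economy than the chosen key step. The tether fixes C1 next to C6, so regiocontrol is at least equal to that of the chlorine-directed aryne. The tertiary oxygen is present from the start, so no aryl nucleophile has to add to a hindered ketone; this is a point on which the alternative is better.
- Against: acetylene homotrimerisation and self-reaction of A4 compete, so dilution and gas handling are needed. A doubly benzylic, propargylic silyl ether is prone to ionise. Replacing silicon by carbon at a doubly ortho-substituted position next to a quaternary carbon is no easier than coupling the chloride of the chosen plan.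
- Comparison: the precursor is short, so overall length would be similar. The risk moves from aryne regiochemistry and an aryl chloride coupling to chemoselective cyclotrimerisation and a carbon–silicon to carbon–carbon exchange.

Alternative 3: Ring A is cut at C4–C5 and C1–C2. This gives the 1,3-bis(silyloxy)diene A6, which supplies C5, C6, C1 and the ester carbon, and the 3-silyloxy enone A7, which supplies C2 with its aryl group, C3 and C4.
- Forward key step: TiCl4 in CH2Cl2 should bring the diene terminus C5 onto the silyloxy-bearing C4, close C1 onto the aryl ketone C2 by a Mukaiyama aldol reaction, and aromatise with loss of silanol and water to the salicylate A8. The C6 hydroxyl would then be triflated and coupled with 9, and the ester would take up two equivalents of 26.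
- In favour: C6 emerges as a phenol, and its triflate is a better coupling partner than the aryl chloride. The ester accepts both identical aryl groups of the methide carbon from one reagent, which exploits the symmetry better than two separate aryl transfers. No cryogenic aryne sequence is needed, so it is operationally equal or simpler.
- Against: the regiochemistry depends on the correct pairing of two ambident partners. The substituent at the diene terminus slows the first bond formation and places a silyloxy group beta to a carbonyl group, where elimination threatens. TiCl4 may strip silyl ethers. The second aryl addition meets the same hindered ketone as in the chosen plan, so it is equal on that point, and the first addition to the flanked ester is harder.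
- Comparison: about five steps to A6 and A7 and four or five after A8 give a length similar to the chosen plan. The chosen plan buys the ring A pattern as a cheap benzaldehyde and rests its regiocontrol on a well-understood halogen effect.

Key step: step 14

## Route

Step 1
Reactants: 1 4-bromophenol
Product: 2 1-bromo-4-(methoxymethoxy)benzene
Conditions: MOMCl, iPr2NEt, CH2Cl2, 0 °C to rt
Reagents that add atoms: chloromethyl methyl ether, COCCl
Why: Williamson-type O-alkylation of the phenol by the reactive chloromethyl ether. The acetal tolerates magnesium insertion, bromine–lithium exchange and palladium catalysis and falls to acid at the end.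

Step 2
Reactants: 3 4-hydroxybenzoic acid
Product: 4 4-hydroxy-N-methoxy-N-methylbenzamide
Conditions: MeNH(OMe)·HCl, EDC·HCl, HOBt, iPr2NEt, DMF, 0 °C to rt
Reagents that add atoms: N,O-dimethylhydroxylamine hydrochloride, CNOC.Cl
Why: Carbodiimide-mediated amidation through the HOBt active ester. The hydroxylamine nitrogen is far more nucleophilic than the phenol, so the amide should form without prior protection.

Step 3
Reactants: 4 4-hydroxy-N-methoxy-N-methylbenzamide
Product: 5 N-methoxy-N-methyl-4-(methoxymethoxy)benzamide
Conditions: MOMCl, iPr2NEt, CH2Cl2, 0 °C to rt
Reagents that add atoms: chloromethyl methyl ether, COCCl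
Why: Williamson-type O-alkylation as in step 1; the amide is inert to the amine base.

Step 4
Reactants: 6 4-iodophenol
Product: 7 1-iodo-4-(methoxymethoxy)benzene
Conditions: MOMCl, iPr2NEt, CH2Cl2, 0 °C to rt
Reagents that add atoms: chloromethyl methyl ether, COCCl
Why: Williamson-type O-alkylation as in step 1; the aryl iodide is untouched.

Step 5
Reactants: 7 1-iodo-4-(methoxymethoxy)benzene
Product: 8 {[4-(methoxymethoxy)phenyl]ethynyl}trimethylsilane
Conditions: ethynyltrimethylsilane, PdCl2(PPh3)2 (cat.), CuI (cat.), Et3N, THF, rt
Reagents that add atoms: ethynyltrimethylsilane, C#C[Si](C)(C)C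
Why: Sonogashira coupling of an aryl iodide, which undergoes oxidative addition at room temperature. The silyl cap prevents double arylation of acetylene.

Step 6
Reactants: 8 {[4-(methoxymethoxy)phenyl]ethynyl}trimethylsilane
Product: 9 1-ethynyl-4-(methoxymethoxy)benzene
Conditions: K2CO3 (cat.), MeOH, rt
Reagents that add atoms: none
Why: Base-catalysed protodesilylation of the alkynylsilane by methanolysis at silicon; the acetal is stable to base.

Step 7
Reactants: 10 2-chloro-4-hydroxybenzaldehyde
Product: 11 2-chloro-4-(methoxymethoxy)benzaldehyde
Conditions: MOMCl, iPr2NEt, CH2Cl2, 0 °C to rt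
Reagents that add atoms: chloromethyl methyl ether, COCCl
Why: Williamson-type O-alkylation of the acidic para-formyl phenol. The acetal will later direct the metalation.

Step 8
Reactants: 11 2-chloro-4-(methoxymethoxy)benzaldehyde
Product: 12 [2-chloro-4-(methoxymethoxy)phenyl]methanol
Conditions: NaBH4, MeOH, 0 °C
Reagents that add atoms: none
Why: Hydride reduction of the aldehyde; the aryl chloride and the acetal are inert to NaBH4.

Step 9
Reactants: 12 [2-chloro-4-(methoxymethoxy)phenyl]methanol
Product: 13 {[2-chloro-4-(methoxymethoxy)benzyl]oxy}triisopropylsilane
Conditions: TIPSCl, imidazole, DMF, rt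
Reagents that add atoms: chlorotriisopropylsilane, CC(C)[Si](Cl)(C(C)C)C(C)C
Why: Imidazole-assisted silylation of the primary alcohol. The bulky silyl ether withstands butyllithium, Grignard reagents and hot carbonate, yet still falls to protic acid in the last step.

Step 10
Reactants: 13 {[2-chloro-4-(methoxymethoxy)benzyl]oxy}triisopropylsilane
Product: 15 {[2-chloro-3-iodo-4-(methoxymethoxy)benzyl]oxy}triisopropylsilane, via ortho-chloro aryllithium 14 (not isolated)
Conditions: n-BuLi, THF, −78 °C, 1 h; I2, THF, −78 °C; aq Na2S2O3
Reagents that add atoms: iodine, II
Why: Directed ortho-metalation: the position between the chlorine and the acetal oxygen is acidified by both, and the acetal coordinates lithium, so deprotonation should occur there. At −78 °C the aryllithium 14 does not lose LiCl and is iodinated by I2.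

Step 11
Reactants: 15 {[2-chloro-3-iodo-4-(methoxymethoxy)benzyl]oxy}triisopropylsilane
Product: 17 3-chloro-2-iodo-4-{[(triisopropylsilyl)oxy]methyl}phenol, via aryl trimethylsilyl ether 16 (not isolated)
Conditions: TMSOTf, 2,2'-bipyridyl, CH2Cl2, 0 °C to rt; then H2O
Reagents that add atoms: none
Why: Chemoselective cleavage of an aryl methoxymethyl ether by a silyl triflate and 2,2'-bipyridyl. The silyl triflate activates the acetal, the bipyridyl takes up the methoxymethyl group, and the phenol oxygen passes to silicon as 16, which hydrolyses on aqueous work-up. No protic acid is present, so the benzylic silyl ether should survive.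

Step 12
Reactants: 17 3-chloro-2-iodo-4-{[(triisopropylsilyl)oxy]methyl}phenol
Product: 18 3-chloro-2-iodo-4-{[(triisopropylsilyl)oxy]methyl}phenyl 4-chlorobenzenesulfonate
Conditions: 4-ClC6H4SO2Cl, Et3N, DMAP (cat.), CH2Cl2, 0 °C to rt
Reagents that add atoms: 4-chlorobenzenesulfonyl chloride, O=S(=O)(Cl)c1ccc(Cl)cc1
Why: DMAP-catalysed sulfonylation of the phenol. This arenesulfonate tolerates iPrMgCl at −78 °C and leaves readily from an ortho-magnesiated arene on warming.

Step 13
Reactants: 2 1-bromo-4-(methoxymethoxy)benzene
Product: 19 4-(methoxymethoxy)phenylmagnesium bromide (THF solution, titrated and used as such)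
Conditions: Mg turnings (activated with a crystal of I2), THF, rt to 40 °C
Reagents that add atoms: magnesium, [Mg]
Why: Grignard reagent formation by insertion of magnesium into the aryl bromide; the acetal is inert.

Step 14
Reactants: 18 3-chloro-2-iodo-4-{[(triisopropylsilyl)oxy]methyl}phenyl 4-chlorobenzenesulfonate; 19 4-(methoxymethoxy)phenylmagnesium bromide; 5 N-methoxy-N-methyl-4-(methoxymethoxy)benzamide
Product: 24 [3-chloro-4'-(methoxymethoxy)-4-{[(triisopropylsilyl)oxy]methyl}biphenyl-2-yl][4-(methoxymethoxy)phenyl]methanone, via magnesioaryl sulfonate 20 (not isolated), via 3-chloroaryne 21 (not isolated), via biarylmagnesium bromide 22 (not isolated), via magnesium hemiaminal chelate 23 (not isolated)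
Conditions: iPrMgCl (1.05 equiv), THF, −78 °C, 30 min; 19 (2.0 equiv), −78 to −10 °C; 5 (3.5 equiv), −10 °C to rt; aq NH4Cl
Reagents that add atoms: none
Why: Iodine–magnesium exchange with iPrMgCl at −78 °C gives 20, which persists at that temperature; on warming it expels 4-chlorobenzenesulfonate, a far better leaving group than the chloride on the other flank, so elimination runs only toward the oxygen-bearing carbon and releases the 3-chloroaryne 21 (C1–C2 triple bond, chlorine on C6). The chlorine withdraws electron density through the sigma framework and bends the aryne so that the distal carbon C2 is the more electrophilic terminus, while the negative charge that builds at C1 lies next to the carbon–chlorine bond; the aryl group of 19 should therefore add at C2, which is also the less hindered end (C3 bears hydrogen), to give 22. The 2,6-disubstituted arylmagnesium 22 then attacks amide 5, and the five-membered magnesium chelate 23 does not collapse before aqueous work-up, so exactly one acyl group is transferred and ketone 24 is released only on quenching. The closest known reaction types are the carbomagnesiation of arynes generated from 2-magnesiated aryl sulfonates with electrophilic trapping of the new arylmagnesium, and the Weinreb ketone synthesis. No ring is closed and no stereocentre is formed; two carbon–carbon bonds are made at the two most crowded neighbours of ring A. The step needs exchange at iodine only (the carbon–chlorine bonds and the sulfonate are inert to iPrMgCl at −78 °C), sulfonate-over-chloride elimination, C2-selective arylation (secured by the C6 chlorine) and single acylation (secured by the chelate). The mixture is not taken above room temperature, where an ortho-chloro arylmagnesium does not yet lose MgBrCl, so no second aryne should form from 22. The surplus of 19 is absorbed by the excess of 5 as a symmetrical diaryl ketone that is removed by chromatography.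

Step 15
Reactants: 24 [3-chloro-4'-(methoxymethoxy)-4-{[(triisopropylsilyl)oxy]methyl}biphenyl-2-yl][4-(methoxymethoxy)phenyl]methanone; 9 1-ethynyl-4-(methoxymethoxy)benzene
Product: 25 [4'-(methoxymethoxy)-3-{[4-(methoxymethoxy)phenyl]ethynyl}-4-{[(triisopropylsilyl)oxy]methyl}biphenyl-2-yl][4-(methoxymethoxy)phenyl]methanone
Conditions: PdCl2(MeCN)2 (5 mol%), XPhos (15 mol%), Cs2CO3, MeCN, 85 °C, slow addition of 9, no copper
Reagents that add atoms: none
Why: Copper-free Sonogashira coupling of an aryl chloride. The bulky, electron-rich XPhos ligand gives a monoligated zerovalent palladium species that inserts into the carbon–chlorine bond, which the ortho carbonyl group activates, and Cs2CO3 deprotonates the palladium-bound alkyne. Leaving out copper and adding 9 slowly suppresses alkyne dimerisation.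

Step 16
Reactants: 25 [4'-(methoxymethoxy)-3-{[4-(methoxymethoxy)phenyl]ethynyl}-4-{[(triisopropylsilyl)oxy]methyl}biphenyl-2-yl][4-(methoxymethoxy)phenyl]methanone; 2 1-bromo-4-(methoxymethoxy)benzene
Product: 27 [4'-(methoxymethoxy)-3-{[4-(methoxymethoxy)phenyl]ethynyl}-4-{[(triisopropylsilyl)oxy]methyl}biphenyl-2-yl]bis[4-(methoxymethoxy)phenyl]methanol, via 4-(methoxymethoxy)phenyllithium 26 (not isolated)
Conditions: 2, n-BuLi, THF, −78 °C, 30 min; then 25, −78 to −30 °C; aq NH4Cl
Reagents that add atoms: none
Why: Bromine–lithium exchange followed by 1,2-addition of the aryllithium to a non-enolisable diaryl ketone. The small, reactive aryllithium should reach the carbonyl carbon despite the two ortho substituents on ring A, and the cold quench keeps the lithium alkoxide from adding to the neighbouring alkyne. The two aryl groups on the new carbinol carbon are identical, so no stereocentre arises.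

Step 17
Reactants: 27 [4'-(methoxymethoxy)-3-{[4-(methoxymethoxy)phenyl]ethynyl}-4-{[(triisopropylsilyl)oxy]methyl}biphenyl-2-yl]bis[4-(methoxymethoxy)phenyl]methanol
Product: 29 selaginellin [4-{[4'-hydroxy-4-(hydroxymethyl)-3-[(4-hydroxyphenyl)ethynyl]biphenyl-2-yl](4-hydroxyphenyl)methylidene}cyclohexa-2,5-dien-1-one], via deprotected triarylcarbinol 28 (not isolated)
Conditions: 3 M aq HCl, MeOH/THF, 45 °C; then aq NaHCO3 to neutrality
Reagents that add atoms: none
Why: Acid-catalysed solvolysis of the three aryl acetals and of the primary silyl ether, followed by ionisation of the triarylcarbinol 28 (fuchsone formation). The carbocation is stabilised by two para-hydroxyphenyl rings and loses a phenolic proton on neutralisation to give the para-quinone methide. Avoiding fluoride and base keeps free alkoxides away from the alkyne.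

## Compound list

1 | 4-bromophenol | Oc1ccc(Br)cc1 | starting material
2 | 1-bromo-4-(methoxymethoxy)benzene | COCOc1ccc(Br)cc1 | intermediate
3 | 4-hydroxybenzoic acid | O=C(O)c1ccc(O)cc1 | starting material
4 | 4-hydroxy-N-methoxy-N-methylbenzamide | CON(C)C(=O)c1ccc(O)cc1 | intermediate
5 | N-methoxy-N-methyl-4-(methoxymethoxy)benzamide | COCOc1ccc(C(=O)N(C)OC)cc1 | intermediate
6 | 4-iodophenol | Oc1ccc(I)cc1 | starting material
7 | 1-iodo-4-(methoxymethoxy)benzene | COCOc1ccc(I)cc1 | intermediate
8 | {[4-(methoxymethoxy)phenyl]ethynyl}trimethylsilane | COCOc1ccc(C#C[Si](C)(C)C)cc1 | intermediate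
9 | 1-ethynyl-4-(methoxymethoxy)benzene | COCOc1ccc(C#C)cc1 | intermediate
10 | 2-chloro-4-hydroxybenzaldehyde | O=Cc1ccc(O)cc1Cl | starting material
11 | 2-chloro-4-(methoxymethoxy)benzaldehyde | COCOc1ccc(C=O)c(Cl)c1 | intermediate
12 | [2-chloro-4-(methoxymethoxy)phenyl]methanol | COCOc1ccc(CO)c(Cl)c1 | intermediate
13 | {[2-chloro-4-(methoxymethoxy)benzyl]oxy}triisopropylsilane | COCOc1ccc(CO[Si](C(C)C)(C(C)C)C(C)C)c(Cl)c1 | intermediate
14 | [2-chloro-6-(methoxymethoxy)-3-{[(triisopropylsilyl)oxy]methyl}phenyl]lithium | COCOc1ccc(CO[Si](C(C)C)(C(C)C)C(C)C)c(Cl)c1[Li] | intermediate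
15 | {[2-chloro-3-iodo-4-(methoxymethoxy)benzyl]oxy}triisopropylsilane | COCOc1ccc(CO[Si](C(C)C)(C(C)C)C(C)C)c(Cl)c1I | intermediate
16 | {3-chloro-2-iodo-4-{[(triisopropylsilyl)oxy]methyl}phenoxy}trimethylsilane | C[Si](C)(C)Oc1ccc(CO[Si](C(C)C)(C(C)C)C(C)C)c(Cl)c1I | intermediate
17 | 3-chloro-2-iodo-4-{[(triisopropylsilyl)oxy]methyl}phenol | Oc1ccc(CO[Si](C(C)C)(C(C)C)C(C)C)c(Cl)c1I | intermediate
18 | 3-chloro-2-iodo-4-{[(triisopropylsilyl)oxy]methyl}phenyl 4-chlorobenzenesulfonate | CC(C)[Si](OCc1ccc(OS(=O)(=O)c2ccc(Cl)cc2)c(I)c1Cl)(C(C)C)C(C)C | intermediate
19 | 4-(methoxymethoxy)phenylmagnesium bromide | COCOc1ccc([Mg]Br)cc1 | intermediate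
20 | {2-chloro-6-[(4-chlorophenyl)sulfonyloxy]-3-{[(triisopropylsilyl)oxy]methyl}phenyl}magnesium chloride | CC(C)[Si](OCc1ccc(OS(=O)(=O)c2ccc(Cl)cc2)c([Mg]Cl)c1Cl)(C(C)C)C(C)C | intermediate
21 | 3-chloro-4-{[(triisopropylsilyl)oxy]methyl}benzyne (1,2-didehydrobenzene; triple bond between the former sulfonate carbon and the former iodine carbon) | ClC1=C(CO[Si](C(C)C)(C(C)C)C(C)C)C=CC#C1 | intermediate
22 | [3-chloro-4'-(methoxymethoxy)-4-{[(triisopropylsilyl)oxy]methyl}biphenyl-2-yl]magnesium bromide | COCOc1ccc(-c2ccc(CO[Si](C(C)C)(C(C)C)C(C)C)c(Cl)c2[Mg]Br)cc1 | intermediate
23 | bromomagnesium [3-chloro-4'-(methoxymethoxy)-4-{[(triisopropylsilyl)oxy]methyl}biphenyl-2-yl][methoxy(methyl)amino][4-(methoxymethoxy)phenyl]methanolate (racemic) | COCOc1ccc(C(O[Mg]Br)(N(C)OC)c2c(-c3ccc(OCOC)cc3)ccc(CO[Si](C(C)C)(C(C)C)C(C)C)c2Cl)cc1 | intermediate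
24 | [3-chloro-4'-(methoxymethoxy)-4-{[(triisopropylsilyl)oxy]methyl}biphenyl-2-yl][4-(methoxymethoxy)phenyl]methanone | COCOc1ccc(C(=O)c2c(-c3ccc(OCOC)cc3)ccc(CO[Si](C(C)C)(C(C)C)C(C)C)c2Cl)cc1 | intermediate
25 | [4'-(methoxymethoxy)-3-{[4-(methoxymethoxy)phenyl]ethynyl}-4-{[(triisopropylsilyl)oxy]methyl}biphenyl-2-yl][4-(methoxymethoxy)phenyl]methanone | COCOc1ccc(C(=O)c2c(-c3ccc(OCOC)cc3)ccc(CO[Si](C(C)C)(C(C)C)C(C)C)c2C#Cc2ccc(OCOC)cc2)cc1 | intermediate
26 | 4-(methoxymethoxy)phenyllithium | COCOc1ccc([Li])cc1 | intermediate
27 | [4'-(methoxymethoxy)-3-{[4-(methoxymethoxy)phenyl]ethynyl}-4-{[(triisopropylsilyl)oxy]methyl}biphenyl-2-yl]bis[4-(methoxymethoxy)phenyl]methanol | COCOc1ccc(C(O)(c2ccc(OCOC)cc2)c2c(-c3ccc(OCOC)cc3)ccc(CO[Si](C(C)C)(C(C)C)C(C)C)c2C#Cc2ccc(OCOC)cc2)cc1 | intermediate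
28 | 4,4'-{hydroxy[4'-hydroxy-4-(hydroxymethyl)-3-[(4-hydroxyphenyl)ethynyl]biphenyl-2-yl]methylene}diphenol | OCc1ccc(-c2ccc(O)cc2)c(C(O)(c2ccc(O)cc2)c2ccc(O)cc2)c1C#Cc1ccc(O)cc1 | intermediate
29 | selaginellin, 4-{[4'-hydroxy-4-(hydroxymethyl)-3-[(4-hydroxyphenyl)ethynyl]biphenyl-2-yl](4-hydroxyphenyl)methylidene}cyclohexa-2,5-dien-1-one (no stereocentre) | O=C1C=CC(=C(c2ccc(O)cc2)c2c(-c3ccc(O)cc3)ccc(CO)c2C#Cc2ccc(O)cc2)C=C1 | target

## Step count and risks

Total step count: 17, counting the preparation of the Grignard solution in step 13. Longest linear sequence: 10 steps (7, 8, 9, 10, 11, 12, 14, 15, 16, 17), from 10 to 29.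

Steps least certain to work:

Step 14 (key step). The most likely failure is slow acyl transfer from the chelating amide to the doubly ortho-substituted arylmagnesium. Protonation during the long reaction time, or loss of magnesium halide toward a second aryne on warming, would then compete. A second concern is erosion of the C2 selectivity in the aryl addition. Fallback: setting out from 18 and 19, the aryne is generated and arylated in the same way, but the arylmagnesium 22 is captured at −40 to 0 °C with purchased 4-(methoxymethoxy)benzaldehyde, a smaller and more electrophilic partner than the amide. This gives [3-chloro-4'-(methoxymethoxy)-4-{[(triisopropylsilyl)oxy]methyl}biphenyl-2-yl][4-(methoxymethoxy)phenyl]methanol F1 (racemic). Oxidation of the doubly benzylic alcohol with Dess–Martin periodinane in CH2Cl2 (or MnO2) comes back to the route at 24. Aldehyde addition followed by oxidation costs one step and removes the dependence on the amide.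

Step 15. Oxidative addition at a chloride flanked by two ortho substituents may be slow at a temperature the terminal alkyne tolerates, so alkyne oligomerisation could outrun the coupling. Fallback: setting out from 9, deprotonation with n-BuLi and quenching with Bu3SnCl gives tributyl{[4-(methoxymethoxy)phenyl]ethynyl}stannane F2. Stille coupling of F2 with 24 (Pd(P(t-Bu)3)2, CsF, dioxane, 100 °C) comes back at 25. The alkynyl group is delivered by transmetalation from tin, no free terminal alkyne is present, and the catalyst type is established for hindered aryl chlorides.

Step 11. Partial loss of the benzylic silyl ether, or incomplete transfer of the methoxymethyl group from an oxygen crowded by the neighbouring iodine, would lower the return of this selective deprotection. Fallback: setting out from 15, both protecting groups are removed with aqueous HCl in THF to give 3-chloro-4-(hydroxymethyl)-2-iodophenol F3. The phenoxide is sulfonylated selectively (4-ClC6H4SO2Cl, K2CO3, acetone, 0 °C) to give 3-chloro-4-(hydroxymethyl)-2-iodophenyl 4-chlorobenzenesulfonate F4. Silylation of the primary alcohol (TIPSCl, imidazole, DMF) comes back at 18. This costs one more step but needs no selectivity between the two protecting groups.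

Step 17. Slow cleavage of the bulky silyl ether could force long exposure of the quinone methide and the alkyne to warm acid. Addition of solvent or of the C5 hydroxymethyl oxygen to the alkyne, or closure of the cation onto the alkyne, could then intervene. Fallback: setting out from 27, the silyl ether is removed first with HF·pyridine buffered with pyridine in THF at 0 °C to rt. This is a fluoride source that produces no free alkoxide, and it gives [4-(hydroxymethyl)-4'-(methoxymethoxy)-3-{[4-(methoxymethoxy)phenyl]ethynyl}biphenyl-2-yl]bis[4-(methoxymethoxy)phenyl]methanol F5. A short treatment of F5 with dilute HCl in MeOH/THF at rt to 40 °C, needed only for the aryl acetals and the ionisation, comes back at 29.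

Further compounds

F1 | step 14 | [3-chloro-4'-(methoxymethoxy)-4-{[(triisopropylsilyl)oxy]methyl}biphenyl-2-yl][4-(methoxymethoxy)phenyl]methanol (racemic) | COCOc1ccc(C(O)c2c(-c3ccc(OCOC)cc3)ccc(CO[Si](C(C)C)(C(C)C)C(C)C)c2Cl)cc1
F2 | step 15 | tributyl{[4-(methoxymethoxy)phenyl]ethynyl}stannane | CCCC[Sn](CCCC)(CCCC)C#Cc1ccc(OCOC)cc1
F3 | step 11 | 3-chloro-4-(hydroxymethyl)-2-iodophenol | OCc1ccc(O)c(I)c1Cl
F4 | step 11 | 3-chloro-4-(hydroxymethyl)-2-iodophenyl 4-chlorobenzenesulfonate | OCc1ccc(OS(=O)(=O)c2ccc(Cl)cc2)c(I)c1Cl
F5 | step 17 | [4-(hydroxymethyl)-4'-(methoxymethoxy)-3-{[4-(methoxymethoxy)phenyl]ethynyl}biphenyl-2-yl]bis[4-(methoxymethoxy)phenyl]methanol | COCOc1ccc(C(O)(c2ccc(OCOC)cc2)c2c(-c3ccc(OCOC)cc3)ccc(CO)c2C#Cc2ccc(OCOC)cc2)cc1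
A1 | alternative 1 | 5,5-bis[4-(methoxymethoxy)phenyl]-3-{1-[(methoxymethoxy)methyl]vinyl}-4-{1-[4-(methoxymethoxy)phenyl]vinyl}furan-2(5H)-one | C=C(COCOC)C1=C(C(=C)c2ccc(OCOC)cc2)C(c2ccc(OCOC)cc2)(c2ccc(OCOC)cc2)OC1=O
A2 | alternative 1 | 6,7-dihydro-7-[(methoxymethoxy)methyl]-3,3,4-tris[4-(methoxymethoxy)phenyl]phthalide, 5,6-dihydro-2-benzofuran-1(3H)-one numbering (cyclohexa-1,3-diene) | COCOCC1=C2C(=O)OC(c3ccc(OCOC)cc3)(c3ccc(OCOC)cc3)C2=C(c2ccc(OCOC)cc2)CC1
A3 | alternative 1 | 7-[(methoxymethoxy)methyl]-3,3,4-tris[4-(methoxymethoxy)phenyl]-2-benzofuran-1(3H)-one | COCOCc1ccc(-c2ccc(OCOC)cc2)c2c1C(=O)OC2(c1ccc(OCOC)cc1)c1ccc(OCOC)cc1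
A4 | alternative 2 | [3-(methoxymethoxy)prop-1-yn-1-yl]dimethyl{[1,1,3-tris[4-(methoxymethoxy)phenyl]prop-2-yn-1-yl]oxy}silane | COCOCC#C[Si](C)(C)OC(C#Cc1ccc(OCOC)cc1)(c1ccc(OCOC)cc1)c1ccc(OCOC)cc1
A5 | alternative 2 | 7-[(methoxymethoxy)methyl]-1,1-dimethyl-3,3,4-tris[4-(methoxymethoxy)phenyl]-1,3-dihydro-2,1-benzoxasilole | COCOCc1ccc(-c2ccc(OCOC)cc2)c2c1[Si](C)(C)OC2(c1ccc(OCOC)cc1)c1ccc(OCOC)cc1
A6 | alternative 3 | 5-(tert-butyldiphenylsilyloxy)-1-methoxy-1,3-bis(trimethylsilyloxy)penta-1,3-diene (alkene geometries not fixed) | COC(O[Si](C)(C)C)=CC(O[Si](C)(C)C)=CCO[Si](c1ccccc1)(c1ccccc1)C(C)(C)C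
A7 | alternative 3 | 1-[4-(triisopropylsilyloxy)phenyl]-3-(trimethylsilyloxy)prop-2-en-1-one (alkene geometry not fixed) | C[Si](C)(C)OC=CC(=O)c1ccc(O[Si](C(C)C)(C(C)C)C(C)C)cc1
A8 | alternative 3 | methyl 3-[(tert-butyldiphenylsilyloxy)methyl]-2-hydroxy-6-[4-(triisopropylsilyloxy)phenyl]benzoate | COC(=O)c1c(O)c(CO[Si](c2ccccc2)(c2ccccc2)C(C)(C)C)ccc1-c1ccc(O[Si](C(C)C)(C(C)C)C(C)C)cc1
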